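**Retrosynthetic overview**

1. The target is (1S,4aS,7S,7aR), with H-1, H-4a and H-7a all cis. The cyclopentane ring, the pyran carbons and C4a/C7/C7a are bought as (4aS,7S,7aR)-nepetalactone 1 (same three descriptors); the benzopyranone ring is bought too.
2. C3–C(=O) bond (key bond): visible-light decarboxylative C–H acylation of enol lactone 1 with keto acid 2 gives 3.
3. C1–C3′ bond at the acyl oxidation level: lactone 3 C-acylates coumarin 4 (pyran ring opens to 5), and acid re-closes the pyran ring as alkylidene 6.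
4. C1–H bond: hydride adds to the C1 oxocarbenium of 6 from the convex face to give 7 (1S). Direct C-arylation of a lactol would be expected to put the aryl group on the convex face, i.e. the C1 epimer.
5. O-Methylation of 7 gives 2-methoxychromone 8. Ring order: cyclopentane and benzopyranone bought; pyran ring opened and re-formed in step 2.

Assumption: (4aS,7S,7aR)-nepetalactone (main constituent of commercial catnip oil, also sold neat), 4-hydroxy-5-methylcoumarin and 4-methyl-2-oxopentanoic acid are taken as purchasable.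

**Route**

Step 1
Reactants: 1 (4aS,7S,7aR)-nepetalactone; 2 4-methyl-2-oxopentanoic acid
Product: 3 (4aS,7S,7aR)-4,7-dimethyl-3-(3-methylbutanoyl)-5,6,7,7a-tetrahydrocyclopenta[c]pyran-1(4aH)-one
Conditions: 2 (2.5 equiv, in portions), [Ir(dF(CF3)ppy)2(dtbbpy)]PF6 (1 mol %), Co(dmgH)2(py)Cl (8 mol %), 2,6-lutidine (0.5 equiv), MeCN, 450 nm LEDs, 25 °C, Ar
Reagents that add atoms: none
Why: Proposed new method: decarboxylative dehydrogenative (Heck-type) C–H acylation of an enol lactone at its oxygen-bearing vinyl carbon — the excited iridium photocatalyst oxidises the carboxylate of 2, loss of CO2 gives the isovaleryl radical, this adds to C3 (the only unsubstituted alkene carbon; the alkene is an enol ester, only weakly donor-substituted, and attack leaves a tertiary C4 radical), and the cobaloxime (divalent cobalt) removes the C3 hydrogen to restore the now ketone-conjugated C3=C4 bond and releases H2; the closest known reaction type is the photoredox/cobaloxime decarboxylative acyl-Heck coupling of α-keto acids with styrenes and enamides; no stereocentre is formed and C4a, C7, C7a are not touched.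

Step 2
Reactants: 3 (4aS,7S,7aR)-4,7-dimethyl-3-(3-methylbutanoyl)-5,6,7,7a-tetrahydrocyclopenta[c]pyran-1(4aH)-one; 4 4-hydroxy-5-methyl-2H-chromen-2-one
Product: 6 (3E)-3-[(4aS,7S,7aR)-4,7-dimethyl-3-(3-methylbutanoyl)-4a,5,6,7-tetrahydrocyclopenta[c]pyran-1(7aH)-ylidene]-5-methyl-2H-chromene-2,4(3H)-dione, via seco acylcoumarin 5 (not isolated)
Conditions: DMAP (1.5 equiv), Et3N (1.5 equiv), CH2Cl2, 25 °C; then TFA (6 equiv), 4 Å MS, 0 → 25 °C
Reagents that add atoms: none
Why: Steglich-type C-acylation of a 4-hydroxycoumarin by an activated ester — DMAP opens the enol lactone (the leaving group is the enolate of a 1,2-diketone) to an acylpyridinium that acylates C3′ of 4, the enolised tricarbonyl 5 being the sink and shielding C7a from epimerisation, and acid then closes the enol OH onto the acyl carbon with loss of water (enol-ether formation) to give the push–pull alkylidene 6; no stereocentre is formed.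

Step 3
Reactants: 6 (3E)-3-[(4aS,7S,7aR)-4,7-dimethyl-3-(3-methylbutanoyl)-4a,5,6,7-tetrahydrocyclopenta[c]pyran-1(7aH)-ylidene]-5-methyl-2H-chromene-2,4(3H)-dione
Product: 7 4-hydroxy-5-methyl-3-[(1S,4aS,7S,7aR)-4,7-dimethyl-3-(3-methylbutanoyl)-1,4a,5,6,7,7a-hexahydrocyclopenta[c]pyran-1-yl]-2H-chromen-2-one
Conditions: TFA (3 equiv), Et3SiH (3 equiv), CH2Cl2, −40 °C
Reagents that add atoms: none
Why: Ionic hydrogenation — TFA protonates the push–pull dione to the cyclic C1 oxocarbenium and Et3SiH delivers hydride to C1 from the convex face of the cis-fused bicycle (the face of H-4a and H-7a, anti to the pseudoaxial C7a–C7 bond), so H-1 ends cis to H-7a and the coumarinyl group on the concave face (1S, substrate control from the bought centres); the conditions are too mild to ionise the C1–O bond of the product or to reduce the enone.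

Step 4
Reactants: 7 4-hydroxy-5-methyl-3-[(1S,4aS,7S,7aR)-4,7-dimethyl-3-(3-methylbutanoyl)-1,4a,5,6,7,7a-hexahydrocyclopenta[c]pyran-1-yl]-2H-chromen-2-one
Product: 8 2-methoxy-5-methyl-3-[(1S,4aS,7S,7aR)-4,7-dimethyl-3-(3-methylbutanoyl)-1,4a,5,6,7,7a-hexahydrocyclopenta[c]pyran-1-yl]-4H-chromen-4-one (target)
Conditions: MeOTf (1.3 equiv), 2,6-di-tert-butyl-4-methylpyridine (1.5 equiv), CH2Cl2, 0 → 25 °C
Reagents that add atoms: methyl trifluoromethanesulfonate, COS(=O)(=O)C(F)(F)F
Why: O-Methylation of a neutral vinylogous acid on its lactone carbonyl oxygen (as in the 4-hydroxy-2-pyrone to 2-methoxy-4-pyrone conversion), followed by loss of the 4-OH proton to the hindered pyridine, gives the 2-methoxy-4-chromenone, the 4-oxygen being shielded by the 5-methyl group and the C3 substituent; no base able to open the C1–O bond is present, so C1 keeps its configuration.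

**Compound list**

1 | (4aS,7S,7aR)-4,7-dimethyl-5,6,7,7a-tetrahydrocyclopenta[c]pyran-1(4aH)-one (cis,trans-nepetalactone) | O=C1OC=C(C)[C@H]2CC[C@H](C)[C@H]21 | starting material
2 | 4-methyl-2-oxopentanoic acid | CC(C)CC(=O)C(=O)O | starting material
3 | (4aS,7S,7aR)-4,7-dimethyl-3-(3-methylbutanoyl)-5,6,7,7a-tetrahydrocyclopenta[c]pyran-1(4aH)-one | O=C1OC(C(=O)CC(C)C)=C(C)[C@H]2CC[C@H](C)[C@H]21 | intermediate
4 | 4-hydroxy-5-methyl-2H-chromen-2-one | Cc1cccc2oc(=O)cc(O)c12 | starting material
5 | 4-hydroxy-3-{[(1R,2S,5S)-2-[(2Z)-3-hydroxy-6-methyl-4-oxohept-2-en-2-yl]-5-methylcyclopentyl]carbonyl}-5-methyl-2H-chromen-2-one (drawn as the enol tautomer) | CC(C)CC(=O)/C(O)=C(C)/[C@H]1CC[C@H](C)[C@H]1C(=O)c1c(O)c2c(C)cccc2oc1=O | intermediate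
6 | (3E)-3-[(4aS,7S,7aR)-4,7-dimethyl-3-(3-methylbutanoyl)-4a,5,6,7-tetrahydrocyclopenta[c]pyran-1(7aH)-ylidene]-5-methyl-2H-chromene-2,4(3H)-dione (4-carbonyl syn to the ring oxygen; the push–pull C=C geometry is labile) | O=C1Oc2cccc(C)c2C(=O)/C1=C1\OC(C(=O)CC(C)C)=C(C)[C@H]2CC[C@H](C)[C@H]21 | intermediate
7 | 4-hydroxy-5-methyl-3-[(1S,4aS,7S,7aR)-4,7-dimethyl-3-(3-methylbutanoyl)-1,4a,5,6,7,7a-hexahydrocyclopenta[c]pyran-1-yl]-2H-chromen-2-one | O=c1oc2cccc(C)c2c(O)c1[C@H]1OC(C(=O)CC(C)C)=C(C)[C@H]2CC[C@H](C)[C@H]21 | intermediate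
8 | 2-methoxy-5-methyl-3-[(1S,4aS,7S,7aR)-4,7-dimethyl-3-(3-methylbutanoyl)-1,4a,5,6,7,7a-hexahydrocyclopenta[c]pyran-1-yl]-4H-chromen-4-one | COc1oc2cccc(C)c2c(=O)c1[C@H]1OC(C(=O)CC(C)C)=C(C)[C@H]2CC[C@H](C)[C@H]21 | target

**Step count and risks**

Total steps: 4. Longest linear sequence: 4 (1 → 3 → 6 → 7 → 8).

Step 1 (the proposed new reaction) is the most likely to fail. The acyl radical is nucleophilic and adds only slowly to a donor-substituted, trisubstituted alkene, so aldehyde formation and decarbonylation compete. Hydrogen loss from the C4 radical toward C4a instead of C3 would also endanger the C4a centre. The fallback uses known chemistry, sets out from 1 and comes back at 3. iBu2AlH (CH2Cl2, −78 °C) reduces 1 to (1R,4aS,7S,7aR)-nepetalactol F1. TBSCl and imidazole give the silyl acetal F2. t-BuLi (THF, −78 → 0 °C) lithiates the oxygen-bearing vinyl carbon as in glycals, and N-methoxy-N,3-dimethylbutanamide gives the ketone F3. TBAF frees the acylated lactol F4, and Ag2CO3 on Celite (benzene, reflux) oxidises it to 3.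

Step 2 is the second risk. The hindered acyl group may transfer slowly or stop at the O-acyl stage, and long exposure to base or acid could epimerise C7a. The fallback sets out from 3 and comes back at 5 and hence 6. LiOH (THF/H2O, 0 °C) opens 3 to the seco acid F5. This acid is joined to 4 by the standard carbodiimide C-acylation of 4-hydroxycoumarins (EDC·HCl, DMAP, CH2Cl2), which gives 5. TFA with 4 Å MS then closes 5 to 6 as in the main route.

Step 3 is the third risk. The 4-hydroxycoumarin 7 can re-open at C1–O under acid, which would lead to the thermodynamically preferred C1 epimer or to over-reduction to a CH2 group. The fallback sets out from 6 and comes back at 8. MeOTf (CH2Cl2, 0 °C) methylates the lactone-type carbonyl oxygen of 6 to give the O-methyl oxocarbenium triflate F6. Et3SiH (−40 °C) then reduces F6 at C1 from the same convex face to give 8 directly, so the epimerisable hydroxycoumarin stage is never passed.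

**Further compounds**

F1 | step 1 | (1R,4aS,7S,7aR)-4,7-dimethyl-1,4a,5,6,7,7a-hexahydrocyclopenta[c]pyran-1-ol (nepetalactol) | O[C@@H]1OC=C(C)[C@H]2CC[C@H](C)[C@H]21
F2 | step 1 | tert-butyl{[(1S,4aS,7S,7aR)-4,7-dimethyl-1,4a,5,6,7,7a-hexahydrocyclopenta[c]pyran-1-yl]oxy}dimethylsilane | CC(C)(C)[Si](C)(C)O[C@@H]1OC=C(C)[C@H]2CC[C@H](C)[C@H]21
F3 | step 1 | 1-[(1S,4aS,7S,7aR)-1-{[tert-butyl(dimethyl)silyl]oxy}-4,7-dimethyl-1,4a,5,6,7,7a-hexahydrocyclopenta[c]pyran-3-yl]-3-methylbutan-1-one | CC(C)(C)[Si](C)(C)O[C@@H]1OC(C(=O)CC(C)C)=C(C)[C@H]2CC[C@H](C)[C@H]21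
F4 | step 1 | 1-[(1R,4aS,7S,7aR)-1-hydroxy-4,7-dimethyl-1,4a,5,6,7,7a-hexahydrocyclopenta[c]pyran-3-yl]-3-methylbutan-1-one | O[C@@H]1OC(C(=O)CC(C)C)=C(C)[C@H]2CC[C@H](C)[C@H]21
F5 | step 2 | (1R,2S,5S)-2-[(2Z)-3-hydroxy-6-methyl-4-oxohept-2-en-2-yl]-5-methylcyclopentane-1-carboxylic acid (drawn as the enol tautomer) | CC(C)CC(=O)/C(O)=C(C)/[C@H]1CC[C@H](C)[C@H]1C(=O)O
F6 | step 3 | (4aS,7S,7aR)-1-(2-methoxy-5-methyl-4-oxo-4H-chromen-3-yl)-4,7-dimethyl-3-(3-methylbutanoyl)-4a,5,6,7-tetrahydro-7aH-cyclopenta[c]pyran-2-ium trifluoromethanesulfonate | COc1oc2cccc(C)c2c(=O)c1C1=[O+]C(C(=O)CC(C)C)=C(C)[C@H]2CC[C@H](C)[C@H]21.[O-]S(=O)(=O)C(F)(F)F
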